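**Plan**
Retrosynthesis: remove the C8 angelate. Cut the γ-lactone at O–C6 and C11–C12, which takes out CO2 and leaves a ten-membered carbocycle with a C11 alkenylboronate and a 6-epi allylic phosphate. Cut C6–C7 (allylboration) to an open-chain allene–enal. Cut C1=C10 (HWE) to aldehyde 4 (C1–C6, C15, from nerol) and phosphono lactone 13 (C7–C11, C13, C14).
Forward order: the chain is joined at C1=C10, the ten-membered ring is closed at C6–C7, the γ-lactone ring is closed last with CO2, then O8 is acylated and the silyl groups are removed.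
Enabling feature: vinylic C11 (of the exocyclic C11=C13) and C6 (allylic to C4=C5) are 1,3-related through C7. The O–C12(=O) atoms of CO2 therefore complete the five-membered ring O–C6–C7–C11–C12, with C11 taking the carbon as a nucleophile and C6 taking the oxygen as an electrophile.
Stereochemistry: C8 comes from asymmetric transfer hydrogenation and C2 from D-proline aminoxylation. C7 and C6 are relayed from C8 in the ring closure, which gives the 6,7-syn (6-epi) alcohol. The CO2 step inverts C6 to the trans-lactone, whereas an acylative lactonisation would give the cis-lactone.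
Alkene geometry: C4=C5 (Z) is bought with nerol, C1=C10 comes from an E-selective HWE on a temporary C14–O8 butyrolactone, and the angelate is bought.

Key step: step 19

Remark: germacrane numbering is used. The ring is C1–C10, C11=C13 is the exocyclic methylene, C12 the lactone carbonyl, C14 the CH2O on C10 and C15 the methyl on C4. Compounds 15–23 are the open chain C6–C5=C4(C15)–C3–C2–C1=C10(C14)–C9–C8–C7=C11=C13. The CIP letter at C7 changes with the O-substituents on C6 and C8, although the spatial arrangement at C7 is the same from 24 to 33.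

Step 1
Reactants: 1 nerol
Product: 2 neryl 4-methoxybenzyl ether
Conditions: NaH, PMBCl, Bu4NI (cat.), THF/DMF, 0 °C to rt
Reagents that add atoms: 4-methoxybenzyl chloride, COc1ccc(CCl)cc1
Why: Williamson etherification of the primary allylic alkoxide leaves the Z double bond of nerol, the source of the C4=C5 geometry, untouched.

Step 2
Reactants: 2 neryl 4-methoxybenzyl ether
Product: 3 6,7-epoxyneryl 4-methoxybenzyl ether (racemic at the epoxide carbon)
Conditions: mCPBA (1.0 equiv), NaHCO3, CH2Cl2, −20 to 0 °C
Reagents that add atoms: 3-chloroperoxybenzoic acid, O=C(OO)c1cccc(Cl)c1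
Why: Prilezhaev epoxidation selects the remote, more electron-rich trisubstituted alkene because C4=C5 is deactivated by the allylic oxygen, and the new stereocentre is destroyed in step 3.

Step 3
Reactants: 3 6,7-epoxyneryl 4-methoxybenzyl ether
Product: 4 (4Z)-6-[(4-methoxybenzyl)oxy]-4-methylhex-4-enal
Conditions: H5IO6, THF/H2O, 0 °C
Reagents that add atoms: none
Why: Periodic acid hydrolyses the epoxide and cleaves the glycol in the same flask (Malaprade cleavage), which leaves the C1 aldehyde without touching the Z-alkene or the PMB ether.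

Step 4
Reactants: 5 methyl 4-chloro-4-oxobutanoate; 6 bis(trimethylsilyl)acetylene
Product: 7 methyl 4-oxo-6-(trimethylsilyl)hex-5-ynoate
Conditions: AlCl3, CH2Cl2, 0 °C
Reagents that add atoms: none
Why: Friedel–Crafts-type acylative ipso-desilylation of the bis-silylalkyne stops after one acylation because the ynone formed is deactivated.

Step 5
Reactants: 7 methyl 4-oxo-6-(trimethylsilyl)hex-5-ynoate
Product: 8 methyl (4S)-4-hydroxy-6-(trimethylsilyl)hex-5-ynoate
Conditions: Ru[(S,S)-TsDPEN](p-cymene) (1 mol %), i-PrOH, rt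
Reagents that add atoms: none
Why: Noyori asymmetric transfer hydrogenation of alkynyl ketones places the alkyne where an aryl group sits in the organised transition state, so the (S,S)-catalyst should set C8 as S while the ester stays inert.

Step 6
Reactants: 8 methyl (4S)-4-hydroxy-6-(trimethylsilyl)hex-5-ynoate
Product: 10 (5S)-5-ethynyloxolan-2-one, via hydroxy alkynoate 9 (not isolated)
Conditions: K2CO3 (cat.), MeOH, 0 °C; then TsOH·H2O (cat.), CH2Cl2, rt
Reagents that add atoms: none
Why: Methanolysis of the alkynyl C–Si bond and acid-catalysed lactonisation of the γ-hydroxy ester act at silicon and at the acyl carbon only, so C8 keeps its configuration.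

Step 7
Reactants: 10 (5S)-5-ethynyloxolan-2-one
Product: 11 (5S)-5-(propa-1,2-dien-1-yl)oxolan-2-one
Conditions: (CH2O)n, CuI, Cy2NH, dioxane, reflux
Reagents that add atoms: formaldehyde (as paraformaldehyde), C=O
Why: Crabbé–Ma homologation (copper-mediated Mannich coupling, then 1,5-hydride transfer with loss of the imine) adds C13 and gives the terminal allene, and the hindered amine should not open the lactone.

Step 8
Reactants: 11 (5S)-5-(propa-1,2-dien-1-yl)oxolan-2-one
Product: 13 diethyl [(5S)-2-oxo-5-(propa-1,2-dienyl)oxolan-3-yl]phosphonate (C10 epimers), via lactone phosphonite 12 (not isolated)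
Conditions: LDA (1.05 equiv), THF, −78 °C; ClP(OEt)2, −78 °C to rt; then 30 % H2O2, 0 °C
Reagents that add atoms: diethyl chlorophosphite, CCOP(Cl)OCC; hydrogen peroxide, OO
Why: Lactone enolates react with P(III) chlorides at carbon and oxidation gives the α-phosphono lactone with one equivalent of base at −78 °C, which spares the allene, and the C10 epimers converge in step 9.

Step 9
Reactants: 4 (4Z)-6-[(4-methoxybenzyl)oxy]-4-methylhex-4-enal; 13 diethyl [(5S)-2-oxo-5-(propa-1,2-dienyl)oxolan-3-yl]phosphonate
Product: 15 E-alkylidene lactone bearing the (2S)-anilinooxy group, via α-aminoxy aldehyde 14 (not isolated)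
Conditions: PhNO, D-proline (20 mol %), MeCN, −20 °C; then 13, LiCl, DBU, MeCN, 0 °C
Reagents that add atoms: nitrosobenzene, O=Nc1ccccc1
Why: D-proline enamine catalysis (α-aminoxylation) sets C2 as S, and the Masamune–Roush Horner–Wadsworth–Emmons reaction of crude 14 should favour the more stable E-alkylidene lactone (C2 trans to C14=O) under conditions too mild to epimerise C2.

Step 10
Reactants: 15 E-alkylidene lactone bearing the (2S)-anilinooxy group
Product: 16 (2S)-hydroxy E-alkylidene lactone
Conditions: Cu(OAc)2 (0.3 equiv), MeOH, rt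
Reagents that add atoms: none
Why: Copper(II)-catalysed N–O cleavage of O-alkyl-N-arylhydroxylamines tolerates the allene, the alkylidene lactone and the PMB ether, and the E geometry keeps the C2 hydroxyl from lactonising onto C14.

Step 11
Reactants: 16 (2S)-hydroxy E-alkylidene lactone
Product: 17 2-O-TBS E-alkylidene lactone
Conditions: TBSCl, imidazole, DMF, rt
Reagents that add atoms: tert-butyldimethylsilyl chloride, CC(C)(C)[Si](C)(C)Cl
Why: Imidazole-promoted silylation of the secondary allylic alcohol is routine and touches no stereocentre.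

Step 12
Reactants: 17 2-O-TBS E-alkylidene lactone
Product: 18 open-chain C14/C8 diol
Conditions: DIBAL-H (4.5 equiv), CH2Cl2, −78 to 0 °C; aq. Rochelle salt
Reagents that add atoms: none
Why: DIBAL-H reduces α-alkylidene lactones by 1,2-addition through the lactol to the diol, which releases C14-OH and C8-OH as a primary/secondary pair while PMB, TBS and the allene stay intact.

Step 13
Reactants: 18 open-chain C14/C8 diol
Product: 19 14-O-TBS ether carrying free C8-OH
Conditions: TBSCl (1.05 equiv), imidazole, CH2Cl2, 0 °C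
Reagents that add atoms: tert-butyldimethylsilyl chloride, CC(C)(C)[Si](C)(C)Cl
Why: Kinetic silylation selects the primary allylic C14 hydroxyl over the secondary, α-branched C8 hydroxyl.

Step 14
Reactants: 19 14-O-TBS ether carrying free C8-OH
Product: 20 8-O-TES ether
Conditions: TESCl, imidazole, DMAP (cat.), CH2Cl2, rt
Reagents that add atoms: chlorotriethylsilane, CC[Si](CC)(CC)Cl
Why: Silylation with the more labile TES group marks O8 for selective release later in the presence of the two TBS ethers, and its bulk shields one face of C7 in step 17.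

Step 15
Reactants: 20 8-O-TES ether
Product: 21 C6 allylic alcohol
Conditions: DDQ (1.2 equiv), CH2Cl2/pH 7 buffer, 0 °C
Reagents that add atoms: none
Why: Oxidative PMB cleavage (hydride abstraction from the electron-rich benzyl ether by DDQ) under buffered conditions leaves the silyl ethers and the allene alone.

Step 16
Reactants: 21 C6 allylic alcohol
Product: 22 (4Z)-allene–enal
Conditions: MnO2, CH2Cl2, rt
Reagents that add atoms: none
Why: Manganese dioxide oxidises only the free allylic alcohol under neutral conditions, so the Z geometry of the enal is kept.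

Step 17
Reactants: 22 (4Z)-allene–enal
Product: 25 ten-membered 6-epi alcohol bearing the C11 pinacol boronate, via bis(boronate) enal 23 (not isolated), via macrocyclic O-boryl ether 24 (not isolated)
Conditions: B2pin2 (1.05 equiv), Pt(dba)2 (3 mol %), PCy3 (6 mol %), toluene (0.1 M), 50 °C; then diluted with toluene to 1 mM, 90 °C; aq. NaHCO3
Reagents that add atoms: bis(pinacolato)diboron, CC1(C)OB(B2OC(C)(C)C(C)(C)O2)OC1(C)C
Why: Platinum-catalysed diboration of the terminal C11=C13 bond gives the (Z)-2-boryl allylboronate 23, whose intramolecular allylboration through a closed chair (the C6–C7 closure known for allyl-chromium and allyl-zinc reagents in germacranes and for allylboronates in medium rings) sets C7 by attack anti to C8–OTES in the A(1,3)-minimised, H8-eclipsed conformer and sets C6 as 6,7-syn (6-epi) because of the Z geometry.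

Step 18
Reactants: 25 ten-membered 6-epi alcohol bearing the C11 pinacol boronate
Product: 26 6-epi allylic diethyl phosphate
Conditions: ClP(O)(OEt)2, Et3N, DMAP (cat.), CH2Cl2, 0 °C; used without delay
Reagents that add atoms: diethyl chlorophosphate, CCOP(=O)(Cl)OCC
Why: O-Phosphorylation proceeds at oxygen with retention at C6 and installs a leaving group that can be handled yet is good enough for an intramolecular displacement.

Step 19
Reactants: 26 6-epi allylic diethyl phosphate
Product: 28 trans-fused α-methylene-γ-butyrolactone (2-OTBS 14-OTBS 8-OTES), via potassium carboxylate 27 (not isolated)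
Conditions: (IPr)CuCl (10 mol %), CO2 (1 atm, solution saturated first), KOt-Bu (1.1 equiv, added last), THF, rt to 65 °C
Reagents that add atoms: carbon dioxide, O=C=O
Why: Proposed new method: tert-butoxide converts the C11 boronate of 26 into an ate complex that transfers the alkenyl group to (IPr)Cu, the C11–Cu bond inserts CO2 to make C11–C12, and an oxygen of the resulting carboxylate 27 displaces the C6 phosphate to make O–C6, so that CO2 acts as a C-electrophile/O-nucleophile linchpin between nucleophilic C11 and electrophilic C6. The closest known reaction types are the NHC–copper-catalysed carboxylation of alkenylboronic esters under 1 atm of CO2 and the copper-catalysed carboxylative coupling of organocopper species, CO2 and allylic halides to allylic esters, and their intramolecular merger on an allylic phosphate has not been described. The only ring closed is the γ-lactone O–C6–C7–C11–C12, by a 5-exo-tet displacement. C6 is the only stereocentre that changes: in the extended C5–C6–C7–C8 conformer of the 6,7-syn isomer the C6–OP bond is antiperiplanar to C7–C11, so backside attack inverts C6 from S to R and gives the trans-fused lactone, an outcome that A(1,3) strain across the Z C4=C5 bond (H7 eclipsing C5) would also favour if the displacement had ion-pair character. The step needs CO2 insertion to outrun C–C coupling of the alkenylcopper with the allyl unit and O-attack at C6 to beat attack at C4: coupling at C6 would give a strained methylenecyclopropane, SN2′ coupling at C4 would have to build a quaternary centre through a conformer in which C7 eclipses C3 across the Z-alkene, the solution is saturated with CO2 before the alkoxide is added, and carboxylate attack at C4 would close a seven- instead of a five-membered ring. Free alkoxide is buffered by boron and by CO2, which protects the phosphate from elimination and the three silyl ethers from cleavage.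

Step 20
Reactants: 28 trans-fused α-methylene-γ-butyrolactone (2-OTBS 14-OTBS 8-OTES)
Product: 29 8-hydroxy lactone
Conditions: PPTS (cat.), MeOH/CH2Cl2 (1:4), 0 °C
Reagents that add atoms: none
Why: Acid-catalysed methanolysis cleaves the TES ether much faster than the TBS ethers, and the non-basic medium avoids lactone migration to O8 and conjugate addition to the methylene lactone.

Step 21
Reactants: 29 8-hydroxy lactone; 30 angelic acid
Product: 32 8-O-angelate bis-TBS ether, via mixed anhydride 31 (not isolated)
Conditions: 30, 2,4,6-trichlorobenzoyl chloride, Et3N, toluene, rt; then 29, toluene, 80 °C (no DMAP)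
Reagents that add atoms: none
Why: Yamaguchi-type mixed-anhydride acylation without a nucleophilic catalyst is the established way to transfer the angeloyl group with its Z geometry intact, and it proceeds at oxygen so C8 stays S.

Step 22
Reactants: 32 8-O-angelate bis-TBS ether
Product: 33 target CNP0270898.1
Conditions: HF·pyridine, pyridine/THF, 0 °C to rt
Reagents that add atoms: none
Why: Buffered fluoride desilylation removes both TBS groups under conditions tolerated by the α-methylene lactone, the angelate and the two allylic alcohols.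

**Compound list**
1 | nerol, (2Z)-3,7-dimethylocta-2,6-dien-1-ol | CC(C)=CCC/C(C)=C\CO | starting material
2 | neryl 4-methoxybenzyl ether | CC(C)=CCC/C(C)=C\COCc1ccc(OC)cc1 | intermediate
3 | 6,7-epoxyneryl 4-methoxybenzyl ether (racemic epoxide) | CC1(C)OC1CC/C(C)=C\COCc1ccc(OC)cc1 | intermediate
4 | (4Z)-6-[(4-methoxybenzyl)oxy]-4-methylhex-4-enal (C1–C6, C15) | O=CCC/C(C)=C\COCc1ccc(OC)cc1 | intermediate
5 | methyl 4-chloro-4-oxobutanoate | COC(=O)CCC(=O)Cl | starting material
6 | bis(trimethylsilyl)acetylene | C[Si](C)(C)C#C[Si](C)(C)C | starting material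
7 | methyl 4-oxo-6-(trimethylsilyl)hex-5-ynoate | COC(=O)CCC(=O)C#C[Si](C)(C)C | intermediate
8 | methyl (4S)-4-hydroxy-6-(trimethylsilyl)hex-5-ynoate | COC(=O)CC[C@H](O)C#C[Si](C)(C)C | intermediate
9 | methyl (4S)-4-hydroxyhex-5-ynoate | COC(=O)CC[C@H](O)C#C | intermediate
10 | (5S)-5-ethynyloxolan-2-one | O=C1CC[C@@H](C#C)O1 | intermediate
11 | (5S)-5-(propa-1,2-dien-1-yl)oxolan-2-one | O=C1CC[C@@H](C=C=C)O1 | intermediate
12 | diethyl [(5S)-2-oxo-5-(propa-1,2-dienyl)oxolan-3-yl]phosphonite (C10 epimers) | CCOP(OCC)C1C[C@@H](C=C=C)OC1=O | intermediate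
13 | diethyl [(5S)-2-oxo-5-(propa-1,2-dienyl)oxolan-3-yl]phosphonate (C10 epimers) | CCOP(=O)(OCC)C1C[C@@H](C=C=C)OC1=O | intermediate
14 | (2S,4Z)-2-(anilinooxy)-6-[(4-methoxybenzyl)oxy]-4-methylhex-4-enal | O=C[C@@H](ONc1ccccc1)C/C(C)=C\COCc1ccc(OC)cc1 | intermediate
15 | (2S,8S)-E-alkylidene lactone: C1=C10 exocyclic to the C14(=O)–O8 butyrolactone, 2-ONHPh, 6-OPMB, 4Z, allene at C7 | COc1ccc(COC/C=C(/C)C[C@H](ONc2ccccc2)/C=C2\C[C@@H](C=C=C)OC2=O)cc1 | intermediate
16 | as 15 with free (2S)-OH | COc1ccc(COC/C=C(/C)C[C@H](O)/C=C2\C[C@@H](C=C=C)OC2=O)cc1 | intermediate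
17 | as 16 with 2-OTBS | COc1ccc(COC/C=C(/C)C[C@H](O[Si](C)(C)C(C)(C)C)/C=C2\C[C@@H](C=C=C)OC2=O)cc1 | intermediate
18 | (2S,8S)-open-chain diol: 6-OPMB, 2-OTBS, free 14-OH and 8-OH, 1(10)E, 4Z, terminal allene | COc1ccc(COC/C=C(/C)C[C@H](O[Si](C)(C)C(C)(C)C)/C=C(/CO)C[C@H](O)C=C=C)cc1 | intermediate
19 | as 18 with 14-OTBS | COc1ccc(COC/C=C(/C)C[C@H](O[Si](C)(C)C(C)(C)C)/C=C(/CO[Si](C)(C)C(C)(C)C)C[C@H](O)C=C=C)cc1 | intermediate
20 | as 19 with 8-OTES | COc1ccc(COC/C=C(/C)C[C@H](O[Si](C)(C)C(C)(C)C)/C=C(/CO[Si](C)(C)C(C)(C)C)C[C@H](O[Si](CC)(CC)CC)C=C=C)cc1 | intermediate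
21 | as 20 with free C6-OH | OC/C=C(/C)C[C@H](O[Si](C)(C)C(C)(C)C)/C=C(/CO[Si](C)(C)C(C)(C)C)C[C@H](O[Si](CC)(CC)CC)C=C=C | intermediate
22 | (2S,8S)-allene–enal (C6 aldehyde, 4Z) | O=C/C=C(/C)C[C@H](O[Si](C)(C)C(C)(C)C)/C=C(/CO[Si](C)(C)C(C)(C)C)C[C@H](O[Si](CC)(CC)CC)C=C=C | intermediate
23 | enal with (7Z)-C7=C11, Bpin on C11 and on C13 | O=C/C=C(/C)C[C@H](O[Si](C)(C)C(C)(C)C)/C=C(/CO[Si](C)(C)C(C)(C)C)C[C@H](O[Si](CC)(CC)CC)/C=C(\CB1OC(C)(C)C(C)(C)O1)B1OC(C)(C)C(C)(C)O1 | intermediate
24 | (2S,6S,7S,8S)-12-norgermacra-1(10)E,4Z,11(13)-triene, 6-OBpin, 11-Bpin, 2-OTBS, 14-OTBS, 8-OTES | C=C(B1OC(C)(C)C(C)(C)O1)[C@H]1[C@@H](OB2OC(C)(C)C(C)(C)O2)/C=C(/C)C[C@H](O[Si](C)(C)C(C)(C)C)/C=C(/CO[Si](C)(C)C(C)(C)C)C[C@@H]1O[Si](CC)(CC)CC | intermediate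
25 | (2S,6S,7S,8S)-6-epi alcohol: as 24 with free 6-OH | C=C(B1OC(C)(C)C(C)(C)O1)[C@H]1[C@@H](O)/C=C(/C)C[C@H](O[Si](C)(C)C(C)(C)C)/C=C(/CO[Si](C)(C)C(C)(C)C)C[C@@H]1O[Si](CC)(CC)CC | intermediate
26 | (2S,6S,7R,8S)-6-O-diethylphosphate of 25 | C=C(B1OC(C)(C)C(C)(C)O1)[C@H]1[C@@H](OP(=O)(OCC)OCC)/C=C(/C)C[C@H](O[Si](C)(C)C(C)(C)C)/C=C(/CO[Si](C)(C)C(C)(C)C)C[C@@H]1O[Si](CC)(CC)CC | intermediate
27 | potassium (2S,6S,7R,8S)-germacratrien-12-oate with the 6-phosphate still in place | C=C(C(=O)[O-])[C@H]1[C@@H](OP(=O)(OCC)OCC)/C=C(/C)C[C@H](O[Si](C)(C)C(C)(C)C)/C=C(/CO[Si](C)(C)C(C)(C)C)C[C@@H]1O[Si](CC)(CC)CC.[K+] | intermediate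
28 | (2S,6R,7S,8S)-germacra-1(10)E,4Z,11(13)-trien-12,6-olide, 2-OTBS, 14-OTBS, 8-OTES (trans-fused) | C=C1C(=O)O[C@@H]2/C=C(/C)C[C@H](O[Si](C)(C)C(C)(C)C)/C=C(/CO[Si](C)(C)C(C)(C)C)C[C@H](O[Si](CC)(CC)CC)[C@@H]12 | intermediate
29 | (2S,6R,7R,8S)-8-hydroxy lactone, 2-OTBS, 14-OTBS | C=C1C(=O)O[C@@H]2/C=C(/C)C[C@H](O[Si](C)(C)C(C)(C)C)/C=C(/CO[Si](C)(C)C(C)(C)C)C[C@H](O)[C@@H]12 | intermediate
30 | angelic acid, (2Z)-2-methylbut-2-enoic acid | C/C=C(/C)C(=O)O | starting material
31 | angelic 2,4,6-trichlorobenzoic anhydride | C/C=C(/C)C(=O)OC(=O)c1c(Cl)cc(Cl)cc1Cl | intermediate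
32 | (2S,6R,7R,8S)-8-O-angelate, 2-OTBS, 14-OTBS | C=C1C(=O)O[C@@H]2/C=C(/C)C[C@H](O[Si](C)(C)C(C)(C)C)/C=C(/CO[Si](C)(C)C(C)(C)C)C[C@H](OC(=O)/C(C)=C\C)[C@@H]12 | intermediate
33 | CNP0270898.1, (2S,6R,7R,8S)-8-angeloyloxy-2,14-dihydroxygermacra-1(10)E,4Z,11(13)-trien-12,6-olide | C=C1C(=O)O[C@@H]2/C=C(/C)C[C@H](O)/C=C(/CO)C[C@H](OC(=O)/C(C)=C\C)[C@@H]12 | target

**Step count**
- Total: 22 steps.
- Longest linear sequence: 19 steps (steps 4–8, then 9–22).

**Steps most likely to fail**

1. Step 19.
   - The alkenylcopper may be protonated, or it may couple with the allyl unit before it meets CO2.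
   - The phosphate may ionise before the carboxylate is in place, which would erode the inversion at C6 or lead to elimination.
   - The fallback uses known chemistry, sets out from 25 and returns at 28.
   - Mitsunobu inversion of 25 (4-nitrobenzoic acid, PPh3, DIAD, toluene, 0 °C) gives the 6R 4-nitrobenzoate F1.
   - Methanolysis (K2CO3, MeOH) gives the 6R alcohol F2.
   - Iodine and NaOH in THF/water exchange the boronate for iodine to give the alkenyl iodide F3.
   - Palladium-catalysed carbonylative lactonisation (Pd(PPh3)4, CO 1 atm, Et3N, THF, 60 °C) closes the acyl C12–O bond with retention at C6 to give 28.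

2. Step 17.
   - The thermal allyl transfer is slow, so intermolecular allylation (oligomerisation) and Z-to-E isomerisation of the enal may compete.
   - Passage through the alternative chair may also compete, which would erode the 6,7-syn relationship.
   - The fallback sets out from 22 and returns at 25. It replaces the preformed allylboronate by a catalytic allylcopper.
   - Compound 22 is added slowly to (SIMes)CuCl (5 mol %), NaOt-Bu (10 mol %) and B2pin2 in THF at rt.
   - Borylcupration of the allene gives the (Z)-2-boryl allylcopper, which is present only in catalytic concentration and adds to the aldehyde at ambient temperature.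
   - The copper alkoxide is turned over by B2pin2 to 24, and hydrolysis gives 25.
   - No compound outside the list is made (F0).

3. Step 21.
   - Acylation of the hindered C8 hydroxyl at 80 °C is slow. This gives time for Z-to-E isomerisation of the angeloyl unit and for migration of the lactone from O6 to O8.
   - The fallback sets out from 29 and returns at 32. It builds the Z-alkene after the ester bond.
   - Compound 29 is acylated at 0 °C with 2-[bis(2,2,2-trifluoroethoxy)phosphoryl]propanoic acid (DCC, DMAP cat., CH2Cl2) to give the phosphonopropionate F4.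
   - Still–Gennari olefination (KHMDS, 18-crown-6, THF, −78 °C, then acetaldehyde) gives the Z-enoate 32.

**Further compounds**
F1 | step 19 | 6R 4-nitrobenzoate (C6 epimer series of 25, other centres as in 25) | C=C(B1OC(C)(C)C(C)(C)O1)[C@H]1[C@H](OC(=O)c2ccc(cc2)[N+](=O)[O-])/C=C(/C)C[C@H](O[Si](C)(C)C(C)(C)C)/C=C(/CO[Si](C)(C)C(C)(C)C)C[C@@H]1O[Si](CC)(CC)CC
F2 | step 19 | 6R alcohol (C6 epimer of 25) | C=C(B1OC(C)(C)C(C)(C)O1)[C@H]1[C@H](O)/C=C(/C)C[C@H](O[Si](C)(C)C(C)(C)C)/C=C(/CO[Si](C)(C)C(C)(C)C)C[C@@H]1O[Si](CC)(CC)CC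
F3 | step 19 | 6R alcohol with iodine on C11 in place of Bpin | C=C(I)[C@H]1[C@H](O)/C=C(/C)C[C@H](O[Si](C)(C)C(C)(C)C)/C=C(/CO[Si](C)(C)C(C)(C)C)C[C@@H]1O[Si](CC)(CC)CC
F0 | step 17 | none | none
F4 | step 21 | 8-O-{2-[bis(2,2,2-trifluoroethoxy)phosphoryl]propanoate} of 29 | C=C1C(=O)O[C@@H]2/C=C(/C)C[C@H](O[Si](C)(C)C(C)(C)C)/C=C(/CO[Si](C)(C)C(C)(C)C)C[C@H](OC(=O)C(C)P(=O)(OCC(F)(F)F)OCC(F)(F)F)[C@@H]12
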